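**Plan**

- Retrosynthetic cuts: the three O–Si bonds; the lactone C3–CH2Ar bond (enolate benzylation); the bond from C5 of the dihydrobenzofuran to its benzylic CH2 (aryl-copper opening of a cyclopropane-fused lactone); the C3–C3a bond of the dihydrofuran, traced back to a chroman-4-one by reversing a shift of C4a from C4 to C3; and the C2–aryl bond of that flavanone (conjugate addition to a chromone).
- Enabling feature: C3 of the 2,3-dihydrobenzofuran carries both the exocyclic one-carbon unit (C3–CH2OH) and the fused aromatic carbon C3a, next to the O1–C2(aryl) unit. This is the imprint of a flavanone whose C4a has moved from C4 to C3 while C4 left the heterocycle (ring B) as a carboxyl carbon.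
- Forward ring order: the pyranone ring B is closed first (chromone), arylated, then contracted to the dihydrofuran in the key step. The γ-butyrolactone arrives preformed from (R)-epichlorohydrin, is attached through its cyclopropane CH2 and is benzylated last.
- Stereochemistry: dihydrobenzofuran C2 (S) comes from a Pd/pyridine–oxazoline conjugate addition. C3 (R) is relayed from C2 in the ring contraction. Lactone C4 (R) comes from (R)-epichlorohydrin, and lactone C3 (R) from alkylation anti to C4.

Key step: step 6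

Assumption: the pyridine–oxazoline/palladium catalyst is taken to attack the chromone from the same enantioface as it does cyclic enones, which makes the (R)-ligand the one that sets C2 as S; if the sense proves opposite, the (S)-ligand is used instead.

**Route**

Step 1
Reactants: 1 1-(2-hydroxy-3-methoxyphenyl)ethanone
Product: 2 1-(5-bromo-2-hydroxy-3-methoxyphenyl)ethanone
Conditions: NBS, MeCN, 0 °C to rt
Reagents that add atoms: N-bromosuccinimide, O=C1CCC(=O)N1Br
Why: Electrophilic aromatic bromination goes para to the free phenol, whose ortho positions are blocked by the acetyl and methoxy groups, and NBS in MeCN avoids bromination of the acetyl methyl group.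

Step 2
Reactants: 2 1-(5-bromo-2-hydroxy-3-methoxyphenyl)ethanone; 3 N,N-dimethylformamide dimethyl acetal
Product: 5 6-bromo-8-methoxy-4H-chromen-4-one, via enaminone 4 (not isolated)
Conditions: 3 (neat), 100 °C; then conc. HCl, CH2Cl2, 40 °C
Reagents that add atoms: N,N-dimethylformamide dimethyl acetal (3), COC(OC)N(C)C
Why: Condensation of the methyl ketone with the amide acetal gives the enaminone, and acid then brings about oxa-Michael addition of the phenol and loss of dimethylamine (enaminone route to chromones).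

Step 3
Reactants: 6 2-methoxy-4-(4,4,5,5-tetramethyl-1,3,2-dioxaborolan-2-yl)phenol
Product: 7 2-methoxy-4-(4,4,5,5-tetramethyl-1,3,2-dioxaborolan-2-yl)phenyl pivalate
Conditions: t-BuCOCl, Et3N, DMAP (cat.), CH2Cl2, 0 °C to rt
Reagents that add atoms: pivaloyl chloride, CC(C)(C)C(=O)Cl
Why: DMAP-catalysed O-acylation of a phenol, to which the pinacol boronate is inert, installs the acyl group that later makes ring C electron-poor.

Step 4
Reactants: 7 2-methoxy-4-(4,4,5,5-tetramethyl-1,3,2-dioxaborolan-2-yl)phenyl pivalate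
Product: 8 [3-methoxy-4-(pivaloyloxy)phenyl]boronic acid
Conditions: NaIO4, NH4OAc, acetone/H2O, rt
Reagents that add atoms: water, O
Why: Periodate cleaves the pinacol as it is released by hydrolysis and so drives the boronate ester to the free boronic acid needed for transmetalation (oxidative deprotection of pinacol boronates), the hindered pivalate surviving the near-neutral medium.

Step 5
Reactants: 5 6-bromo-8-methoxy-4H-chromen-4-one; 8 [3-methoxy-4-(pivaloyloxy)phenyl]boronic acid
Product: 9 (2S)-6-bromo-8-methoxy-2-[3-methoxy-4-(pivaloyloxy)phenyl]chroman-4-one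
Conditions: Pd(OCOCF3)2 (5 mol%), (R)-4-tert-butyl-2-(pyridin-2-yl)-4,5-dihydrooxazole (6 mol%), NH4PF6 (30 mol%), H2O (5 equiv), ClCH2CH2Cl, 60 °C
Reagents that add atoms: none
Why: Asymmetric conjugate addition of an arylboronic acid to a chromone under cationic divalent-palladium catalysis with a pyridine–oxazoline ligand, in which transmetalation, enantioface-selective insertion of C2=C3 into the aryl–palladium bond under control of the tert-butyl oxazoline and protonolysis of the palladium enolate set C2 as S, and the aryl bromide is spared because no zerovalent palladium lies on the cycle.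

Step 6
Reactants: 9 (2S)-6-bromo-8-methoxy-2-[3-methoxy-4-(pivaloyloxy)phenyl]chroman-4-one; 10 trimethyl orthoformate
Product: 13 methyl (2S,3S)-5-bromo-7-methoxy-2-[3-methoxy-4-(pivaloyloxy)phenyl]-2,3-dihydro-1-benzofuran-3-carboxylate, via enol ether 11 (not isolated), via C3 iodane 12 (not isolated)
Conditions: PhI(OAc)2 (1.3 equiv), HC(OMe)3 (10, solvent), conc. H2SO4, rt; aq. NaHCO3
Reagents that add atoms: trimethyl orthoformate (10), COC(OC)OC; water, O
Why: Acid and orthoformate turn ketone 9 into enol ether 11; PhI(OAc)2 delivers trivalent iodine to C3 anti to the equatorial C2 aryl while methanol caps C4, and in the resulting iodane 12 the fused aryl carbon C4a, antiperiplanar to the equatorial C3–I bond, shifts from C4 to C3 as iodobenzene departs, the dimethoxycarbenium ion left at C4 being hydrolysed to the methyl ester on work-up. The closest known reaction type is the oxidative 1,2-aryl migration of aryl ketone enol ethers with hypervalent iodine or thallium trinitrate, which on flavanones is an established ring contraction to methyl trans-2-aryl-2,3-dihydrobenzofuran-3-carboxylates. The dihydrofuran is formed by contraction and not by cyclisation: C4a bridges C3 and C4 in a phenonium-like three-membered transition structure and ends bonded to C3 only, which creates the C3–C3a bond and pushes C4 out of the ring. The new stereocentre C3 is controlled by C2, since anti iodination followed by migration with inversion places the ester trans to the aryl group, (2S,3S), which is also the more stable arrangement, and C2 is not involved in any bond change. The step needs C4a to migrate in preference to a 2,3-shift of ring C (isoflavone) and to loss of H2 (flavone); the pivaloyloxy group para and the methoxy group meta to C1' make ring C a poor migrating group, O1 ortho to C4a makes the fused ring a good one, and the two methoxy groups on C4 stabilise the cation that the shift leaves behind.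

Step 7
Reactants: 13 methyl (2S,3S)-5-bromo-7-methoxy-2-[3-methoxy-4-(pivaloyloxy)phenyl]-2,3-dihydro-1-benzofuran-3-carboxylate
Product: 14 4-[(2S,3R)-5-bromo-3-(hydroxymethyl)-7-methoxy-2,3-dihydro-1-benzofuran-2-yl]-2-methoxyphenol
Conditions: LiAlH4, THF, 0 °C; H2O, aq. NaOH
Reagents that add atoms: none
Why: LiAlH4 reduction of the methyl ester to the primary alcohol with simultaneous reductive cleavage of the aryl pivalate, fast enough at 0 °C that the aryl bromide and the two stereocentres are not touched (C3 changes its descriptor to R only through the priority rules).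

Step 8
Reactants: 14 4-[(2S,3R)-5-bromo-3-(hydroxymethyl)-7-methoxy-2,3-dihydro-1-benzofuran-2-yl]-2-methoxyphenol
Product: 15 (2S,3R)-5-bromo-7-methoxy-2-[3-methoxy-4-(triisopropylsilyloxy)phenyl]-3-[(triisopropylsilyloxy)methyl]-2,3-dihydro-1-benzofuran
Conditions: i-Pr3SiCl, imidazole, DMAP (cat.), DMF, rt to 40 °C
Reagents that add atoms: chlorotriisopropylsilane, CC(C)[Si](Cl)(C(C)C)C(C)C
Why: Imidazole-promoted silylation of the phenol and the primary alcohol gives triisopropylsilyl ethers robust enough for Grignard formation, hot LiCl in DMSO and the lithium amide base of the later steps.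

Step 9
Reactants: 16 (R)-epichlorohydrin; 17 diethyl malonate
Product: 18 ethyl (1S,5R)-2-oxo-3-oxabicyclo[3.1.0]hexane-1-carboxylate
Conditions: NaOEt, EtOH, 0 °C to reflux
Reagents that add atoms: none
Why: In this known epichlorohydrin–malonate cyclopropanation–lactonisation, malonate opens the epoxide at its CH2, the alkoxide re-forms an epoxide by displacing chloride, the malonate carbanion opens it by 3-exo-tet attack with inversion and the freed alkoxide lactonises onto the cis ester, so that the epichlorohydrin centre becomes C5 (R) and the cis ring fusion fixes C1 (S).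

Step 10
Reactants: 15 (2S,3R)-5-bromo-7-methoxy-2-[3-methoxy-4-(triisopropylsilyloxy)phenyl]-3-[(triisopropylsilyloxy)methyl]-2,3-dihydro-1-benzofuran; 18 ethyl (1S,5R)-2-oxo-3-oxabicyclo[3.1.0]hexane-1-carboxylate
Product: 20 ethyl (4R)-4-({(2S,3R)-7-methoxy-2-[3-methoxy-4-(triisopropylsilyloxy)phenyl]-3-[(triisopropylsilyloxy)methyl]-2,3-dihydro-1-benzofuran-5-yl}methyl)-2-oxotetrahydrofuran-3-carboxylate, via arylmagnesium bromide 19 (not isolated)
Conditions: Mg turnings (activated with i-Bu2AlH, 1 mol%), LiCl, THF, 25 °C; then CuI (15 mol%), 18 (1.5 equiv), −30 to 0 °C; H2O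
Reagents that add atoms: none
Why: LiCl-assisted magnesium insertion gives the aryl Grignard reagent, and copper-catalysed homoconjugate addition (organocuprate opening of a cyclopropane-1,1-dicarbonyl compound) delivers the aryl group to the unhindered cyclopropane CH2 with cleavage of the C1–C6 bond, which leaves C5 of 18 untouched as the 4R centre of the lactone.

Step 11
Reactants: 20 ethyl (4R)-4-({(2S,3R)-7-methoxy-2-[3-methoxy-4-(triisopropylsilyloxy)phenyl]-3-[(triisopropylsilyloxy)methyl]-2,3-dihydro-1-benzofuran-5-yl}methyl)-2-oxotetrahydrofuran-3-carboxylate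
Product: 21 (4R)-4-({(2S,3R)-7-methoxy-2-[3-methoxy-4-(triisopropylsilyloxy)phenyl]-3-[(triisopropylsilyloxy)methyl]-2,3-dihydro-1-benzofuran-5-yl}methyl)dihydrofuran-2(3H)-one
Conditions: LiCl, H2O, DMSO, 140 °C
Reagents that add atoms: none
Why: Krapcho dealkoxycarbonylation removes the ester of the malonate-type lactone under neutral conditions that the lactone, the silyl ethers and the C4 centre should tolerate.

Step 12
Reactants: 22 vanillin (4-hydroxy-3-methoxybenzaldehyde)
Product: 23 3-methoxy-4-(triisopropylsilyloxy)benzaldehyde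
Conditions: i-Pr3SiCl, imidazole, DMF, rt
Reagents that add atoms: chlorotriisopropylsilane, CC(C)[Si](Cl)(C(C)C)C(C)C
Why: Standard imidazole-promoted silylation of the phenol protects it with the same group as in 15 so that one fluoride treatment can end the synthesis.

Step 13
Reactants: 23 3-methoxy-4-(triisopropylsilyloxy)benzaldehyde
Product: 24 [3-methoxy-4-(triisopropylsilyloxy)phenyl]methanol
Conditions: NaBH4, MeOH, 0 °C
Reagents that add atoms: none
Why: Borohydride reduction of the aromatic aldehyde to the benzylic alcohol leaves the aryl silyl ether intact.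

Step 14
Reactants: 24 [3-methoxy-4-(triisopropylsilyloxy)phenyl]methanol
Product: 25 [4-(bromomethyl)-2-methoxyphenoxy]triisopropylsilane
Conditions: CBr4, PPh3, CH2Cl2, 0 °C
Reagents that add atoms: carbon tetrabromide, BrC(Br)(Br)Br
Why: Appel bromination converts the benzylic alcohol into the bromide under neutral conditions that avoid acid-induced loss of the para-silyloxy group.

Step 15
Reactants: 21 (4R)-4-({(2S,3R)-7-methoxy-2-[3-methoxy-4-(triisopropylsilyloxy)phenyl]-3-[(triisopropylsilyloxy)methyl]-2,3-dihydro-1-benzofuran-5-yl}methyl)dihydrofuran-2(3H)-one; 25 [4-(bromomethyl)-2-methoxyphenoxy]triisopropylsilane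
Product: 27 (3R,4R)-3-[3-methoxy-4-(triisopropylsilyloxy)benzyl]-4-({(2S,3R)-7-methoxy-2-[3-methoxy-4-(triisopropylsilyloxy)phenyl]-3-[(triisopropylsilyloxy)methyl]-2,3-dihydro-1-benzofuran-5-yl}methyl)dihydrofuran-2(3H)-one, via lithium enolate 26 (not isolated)
Conditions: LiN(SiMe3)2, THF, −78 °C; then 25, DMPU, −78 to −40 °C
Reagents that add atoms: none
Why: Alkylation of the lithium enolate of a β-substituted γ-butyrolactone with a benzylic bromide takes place anti to the C4 substituent and so sets C3 as R in the trans-dibenzylbutyrolactone (the standard enolate alkylation route to such lignans).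

Step 16
Reactants: 27 (3R,4R)-3-[3-methoxy-4-(triisopropylsilyloxy)benzyl]-4-({(2S,3R)-7-methoxy-2-[3-methoxy-4-(triisopropylsilyloxy)phenyl]-3-[(triisopropylsilyloxy)methyl]-2,3-dihydro-1-benzofuran-5-yl}methyl)dihydrofuran-2(3H)-one
Product: 28 lappaol A, (3R,4R)-3-(4-hydroxy-3-methoxybenzyl)-4-{[(2S,3R)-2-(4-hydroxy-3-methoxyphenyl)-3-(hydroxymethyl)-7-methoxy-2,3-dihydro-1-benzofuran-5-yl]methyl}dihydrofuran-2(3H)-one
Conditions: Bu4NF, AcOH, THF, 0 °C to rt
Reagents that add atoms: none
Why: Fluoride-mediated desilylation frees the two phenols and the primary alcohol, and the acetic acid buffer keeps the phenoxides protonated so that the lactone, its epimerisable C3 and the benzylic C2–O bond are not exposed to base.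

**Compound list**

1 | 1-(2-hydroxy-3-methoxyphenyl)ethanone | CC(=O)c1cccc(OC)c1O | starting material
2 | 1-(5-bromo-2-hydroxy-3-methoxyphenyl)ethanone | CC(=O)c1cc(Br)cc(OC)c1O | intermediate
3 | N,N-dimethylformamide dimethyl acetal | COC(OC)N(C)C | starting material
4 | (E)-1-(5-bromo-2-hydroxy-3-methoxyphenyl)-3-(dimethylamino)prop-2-en-1-one | CN(C)/C=C/C(=O)c1cc(Br)cc(OC)c1O | intermediate (not isolated)
5 | 6-bromo-8-methoxy-4H-chromen-4-one | COc1cc(Br)cc2c(=O)ccoc12 | intermediate
6 | 2-methoxy-4-(4,4,5,5-tetramethyl-1,3,2-dioxaborolan-2-yl)phenol | COc1cc(B2OC(C)(C)C(C)(C)O2)ccc1O | starting material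
7 | 2-methoxy-4-(4,4,5,5-tetramethyl-1,3,2-dioxaborolan-2-yl)phenyl pivalate | COc1cc(B2OC(C)(C)C(C)(C)O2)ccc1OC(=O)C(C)(C)C | intermediate
8 | [3-methoxy-4-(pivaloyloxy)phenyl]boronic acid | COc1cc(B(O)O)ccc1OC(=O)C(C)(C)C | intermediate
9 | (2S)-6-bromo-8-methoxy-2-[3-methoxy-4-(pivaloyloxy)phenyl]chroman-4-one | Brc1cc(OC)c2c(c1)C(=O)C[C@@H](c1ccc(OC(=O)C(C)(C)C)c(OC)c1)O2 | intermediate
10 | trimethyl orthoformate | COC(OC)OC | starting material
11 | (2S)-6-bromo-4,8-dimethoxy-2-[3-methoxy-4-(pivaloyloxy)phenyl]-2H-chromene | Brc1cc(OC)c2c(c1)C(OC)=C[C@@H](c1ccc(OC(=O)C(C)(C)C)c(OC)c1)O2 | intermediate (not isolated)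
12 | (2R,3R)-3-[acetoxy(phenyl)iodanyl]-6-bromo-4,4,8-trimethoxy-2-[3-methoxy-4-(pivaloyloxy)phenyl]chromane (iodine trans to the 2-aryl group) | Brc1cc(OC)c2c(c1)C(OC)(OC)[C@H]([I](OC(C)=O)c1ccccc1)[C@@H](c1ccc(OC(=O)C(C)(C)C)c(OC)c1)O2 | intermediate (not isolated)
13 | methyl (2S,3S)-5-bromo-7-methoxy-2-[3-methoxy-4-(pivaloyloxy)phenyl]-2,3-dihydro-1-benzofuran-3-carboxylate | Brc1cc(OC)c2c(c1)[C@H](C(=O)OC)[C@@H](c1ccc(OC(=O)C(C)(C)C)c(OC)c1)O2 | intermediate
14 | 4-[(2S,3R)-5-bromo-3-(hydroxymethyl)-7-methoxy-2,3-dihydro-1-benzofuran-2-yl]-2-methoxyphenol | Brc1cc(OC)c2c(c1)[C@H](CO)[C@@H](c1ccc(O)c(OC)c1)O2 | intermediate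
15 | (2S,3R)-5-bromo-7-methoxy-2-[3-methoxy-4-(triisopropylsilyloxy)phenyl]-3-[(triisopropylsilyloxy)methyl]-2,3-dihydro-1-benzofuran | Brc1cc(OC)c2c(c1)[C@H](CO[Si](C(C)C)(C(C)C)C(C)C)[C@@H](c1ccc(O[Si](C(C)C)(C(C)C)C(C)C)c(OC)c1)O2 | intermediate
16 | (R)-epichlorohydrin | ClC[C@H]1CO1 | starting material
17 | diethyl malonate | CCOC(=O)CC(=O)OCC | starting material
18 | ethyl (1S,5R)-2-oxo-3-oxabicyclo[3.1.0]hexane-1-carboxylate | O=C1OC[C@@H]2C[C@]12C(=O)OCC | intermediate
19 | {(2S,3R)-7-methoxy-2-[3-methoxy-4-(triisopropylsilyloxy)phenyl]-3-[(triisopropylsilyloxy)methyl]-2,3-dihydro-1-benzofuran-5-yl}magnesium bromide | Br[Mg]c1cc(OC)c2c(c1)[C@H](CO[Si](C(C)C)(C(C)C)C(C)C)[C@@H](c1ccc(O[Si](C(C)C)(C(C)C)C(C)C)c(OC)c1)O2 | intermediate (not isolated)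
20 | ethyl (4R)-4-({(2S,3R)-7-methoxy-2-[3-methoxy-4-(triisopropylsilyloxy)phenyl]-3-[(triisopropylsilyloxy)methyl]-2,3-dihydro-1-benzofuran-5-yl}methyl)-2-oxotetrahydrofuran-3-carboxylate (lactone C3 is a labile malonate-type centre, drawn undefined) | CCOC(=O)C1C(=O)OC[C@@H]1Cc1cc(OC)c2c(c1)[C@H](CO[Si](C(C)C)(C(C)C)C(C)C)[C@@H](c1ccc(O[Si](C(C)C)(C(C)C)C(C)C)c(OC)c1)O2 | intermediate
21 | (4R)-4-({(2S,3R)-7-methoxy-2-[3-methoxy-4-(triisopropylsilyloxy)phenyl]-3-[(triisopropylsilyloxy)methyl]-2,3-dihydro-1-benzofuran-5-yl}methyl)dihydrofuran-2(3H)-one | O=C1C[C@@H](Cc2cc(OC)c3c(c2)[C@H](CO[Si](C(C)C)(C(C)C)C(C)C)[C@@H](c2ccc(O[Si](C(C)C)(C(C)C)C(C)C)c(OC)c2)O3)CO1 | intermediate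
22 | vanillin | COc1cc(C=O)ccc1O | starting material
23 | 3-methoxy-4-(triisopropylsilyloxy)benzaldehyde | COc1cc(C=O)ccc1O[Si](C(C)C)(C(C)C)C(C)C | intermediate
24 | [3-methoxy-4-(triisopropylsilyloxy)phenyl]methanol | COc1cc(CO)ccc1O[Si](C(C)C)(C(C)C)C(C)C | intermediate
25 | [4-(bromomethyl)-2-methoxyphenoxy]triisopropylsilane | COc1cc(CBr)ccc1O[Si](C(C)C)(C(C)C)C(C)C | intermediate
26 | lithium enolate of 21 (lithium (4R)-4-(arylmethyl)-4,5-dihydrofuran-2-olate) | [Li]OC1=C[C@@H](Cc2cc(OC)c3c(c2)[C@H](CO[Si](C(C)C)(C(C)C)C(C)C)[C@@H](c2ccc(O[Si](C(C)C)(C(C)C)C(C)C)c(OC)c2)O3)CO1 | intermediate (not isolated)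
27 | (3R,4R)-3-[3-methoxy-4-(triisopropylsilyloxy)benzyl]-4-({(2S,3R)-7-methoxy-2-[3-methoxy-4-(triisopropylsilyloxy)phenyl]-3-[(triisopropylsilyloxy)methyl]-2,3-dihydro-1-benzofuran-5-yl}methyl)dihydrofuran-2(3H)-one | COc1cc(C[C@H]2C(=O)OC[C@@H]2Cc2cc(OC)c3c(c2)[C@H](CO[Si](C(C)C)(C(C)C)C(C)C)[C@@H](c2ccc(O[Si](C(C)C)(C(C)C)C(C)C)c(OC)c2)O3)ccc1O[Si](C(C)C)(C(C)C)C(C)C | intermediate
28 | lappaol A | COc1cc(C[C@H]2C(=O)OC[C@@H]2Cc2cc(OC)c3c(c2)[C@H](CO)[C@@H](c2ccc(O)c(OC)c2)O3)ccc1O | target

**Step count and risks**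

Total steps: 16. Longest linear sequence: 10 steps (steps 1, 2, 5, 6, 7, 8, 10, 11, 15, 16).

Steps most likely to fail:

1. Step 6. Loss of iodobenzene and a proton from the C3 iodane (dehydrogenation to the flavone) or a shift of ring C in place of C4a may outrun the ring contraction, and acid-promoted methanolysis of the pivalate would make ring C more prone to migrate. Fallback, from 9 back to 13, with the same C4a shift but no oxidant present when it occurs:
   - 9 is brominated at C3 with PhNMe3Br3 in THF at 0 °C to the (2R,3R)-3,6-dibromo-8-methoxy-2-[3-methoxy-4-(pivaloyloxy)phenyl]chroman-4-one F1 (bromine trans to the aryl group; the C2 arrangement is unchanged).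
   - Ketalisation with HC(OMe)3, MeOH and TsOH gives the (2R,3R)-3,6-dibromo-4,4,8-trimethoxy-2-[3-methoxy-4-(pivaloyloxy)phenyl]chromane F2.
   - AgBF4 in MeOH at 50 °C ionises the equatorial C–Br bond with participation of the antiperiplanar C4a (1,2-aryl shift of an α-halo ketal, the reaction type used for 2-arylalkanoic esters) and gives 13 after aqueous work-up.

2. Step 10. Incomplete magnesium insertion, protonation of the aryl Grignard reagent, or attack on the lactone and ester carbonyls of 18 in place of homoconjugate opening would waste the advanced aryl bromide. Fallback, from 15 back to 21, which forms the same aryl–CH2 bond by cross-coupling and bypasses 20 and step 11: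
   - (R)-paraconic acid [(3R)-5-oxotetrahydrofuran-3-carboxylic acid] is reduced with BH3·SMe2 to (S)-4-(hydroxymethyl)dihydrofuran-2(3H)-one F3.
   - I2, PPh3 and imidazole convert it into (R)-4-(iodomethyl)dihydrofuran-2(3H)-one F4.
   - Zinc dust with LiCl in THF gives {[(3R)-5-oxotetrahydrofuran-3-yl]methyl}zinc iodide F5.
   - Negishi coupling of F5 with 15 [Pd(OAc)2, 2-dicyclohexylphosphino-2',6'-dimethoxybiphenyl, THF, 50 °C, zerovalent palladium formed in situ] gives 21.

3. Step 5. Insufficient enantioface discrimination on the 8-methoxy chromone, or deposition of palladium metal followed by insertion into the C–Br bond, would lower the optical purity or the yield. Fallback, from 5 (with 8) back to 9, replacing asymmetric C–C bond formation by a kinetic resolution: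
   - Achiral conjugate addition with Pd(OCOCF3)2 and 2,2'-bipyridine gives the racemic 6-bromo-8-methoxy-2-[3-methoxy-4-(pivaloyloxy)phenyl]chroman-4-one F6.
   - Asymmetric transfer hydrogenation with RuCl(p-cymene)[(R,R)-TsDPEN] in HCO2H/Et3N should reduce the (2R)-ketone selectively to the (2R,4R)-cis-6-bromo-8-methoxy-2-[3-methoxy-4-(pivaloyloxy)phenyl]chroman-4-ol F7.
   - The unreacted (2S)-ketone 9 is separated by chromatography.

**Further compounds**

F1 | step 6 | (2R,3R)-3,6-dibromo-8-methoxy-2-[3-methoxy-4-(pivaloyloxy)phenyl]chroman-4-one | Brc1cc(OC)c2c(c1)C(=O)[C@H](Br)[C@@H](c1ccc(OC(=O)C(C)(C)C)c(OC)c1)O2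
F2 | step 6 | (2R,3R)-3,6-dibromo-4,4,8-trimethoxy-2-[3-methoxy-4-(pivaloyloxy)phenyl]chromane | Brc1cc(OC)c2c(c1)C(OC)(OC)[C@H](Br)[C@@H](c1ccc(OC(=O)C(C)(C)C)c(OC)c1)O2
F3 | step 10 | (S)-4-(hydroxymethyl)dihydrofuran-2(3H)-one | O=C1C[C@@H](CO)CO1
F4 | step 10 | (R)-4-(iodomethyl)dihydrofuran-2(3H)-one | O=C1C[C@@H](CI)CO1
F5 | step 10 | {[(3R)-5-oxotetrahydrofuran-3-yl]methyl}zinc iodide | O=C1C[C@@H](C[Zn]I)CO1
F6 | step 5 | racemic 6-bromo-8-methoxy-2-[3-methoxy-4-(pivaloyloxy)phenyl]chroman-4-one | Brc1cc(OC)c2c(c1)C(=O)CC(c1ccc(OC(=O)C(C)(C)C)c(OC)c1)O2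
F7 | step 5 | (2R,4R)-cis-6-bromo-8-methoxy-2-[3-methoxy-4-(pivaloyloxy)phenyl]chroman-4-ol | Brc1cc(OC)c2c(c1)[C@H](O)C[C@H](c1ccc(OC(=O)C(C)(C)C)c(OC)c1)O2
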